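**Plan**

- Numbering in each quinone ring: C1 chain carbon, C2 biaryl carbon, C3 C=O, C4 C–CH3, C5 C–OH, C6 C=O. Ring A carries the 2-(2-methoxyphenyl)ethyl chain and ring B the 2-phenylethyl chain.
- Enabling feature: the para carbonyl carbons C6 and C3 sit directly on C1 and C2. C1=C2 therefore maps onto an alkyne, C6 onto an alkoxycarbene carbon, C3 onto CO and C5=C4 onto a propenyl group, and C2–C2' is the central single bond of a conjugated 1,3-diyne.
- Cuts, in order: the two C5–O bonds (hydroxyquinone back to C5–H quinone, then to the 4-methoxyphenol); C1–C6, C2–C3 and C3–C4 in both rings at once; the sp–sp bond of the diyne; the benzyl–propargyl bond of the anisylbutyne.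
- Forward: the eight-carbon chain between the two arenes is joined first (alkylation, Cadiot–Chodkiewicz coupling). Rings A and B then close in one flask on the existing C2–C2' bond. Oxidation, epoxidation and isomerisation set the quinones and the C5 hydroxyls.
- Stereochemistry: the target has no stereocentre. The hindered C2–C2' axis forms racemic, and the epoxide stereocentres of the penultimate compound are transient.

Key step: step 6

Assumption: the target SMILES carries no stereodescriptor, so no configuration of the C2–C2' axis is aimed at.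

**Step 1**
Reactants: 1 1-(trimethylsilyl)prop-1-yne; 2 2-methoxybenzyl chloride
Product: 4 [4-(2-methoxyphenyl)but-1-yn-1-yl]trimethylsilane, via 3-(trimethylsilyl)prop-2-ynyllithium 3 (not isolated)
Conditions: 1, n-BuLi, THF, −78 to −20 °C; then 2, −78 °C to rt
Reagents that add atoms: none
Why: Propargylic lithiation of a 1-silylpropyne followed by SN2 alkylation with a benzylic chloride; the silyl group blocks the acetylenic terminus and steers attack to the propargylic rather than the allenic carbon.

**Step 2**
Reactants: 4 [4-(2-methoxyphenyl)but-1-yn-1-yl]trimethylsilane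
Product: 5 1-(but-3-yn-1-yl)-2-methoxybenzene
Conditions: K2CO3 (cat.), MeOH, rt
Reagents that add atoms: none
Why: Base-catalysed protodesilylation of an alkynylsilane in methanol, to which the aryl methyl ether is inert.

**Step 3**
Reactants: 6 4-phenylbut-1-yne
Product: 7 (4-bromobut-3-yn-1-yl)benzene
Conditions: NBS, AgNO3 (10 mol %), acetone, rt, dark
Reagents that add atoms: N-bromosuccinimide, O=C1CCC(=O)N1Br
Why: AgNO3-catalysed electrophilic bromination of a terminal alkyne; the halogen goes on the partner without an activated arene, so ring bromination of the anisole cannot arise.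

**Step 4**
Reactants: 5 1-(but-3-yn-1-yl)-2-methoxybenzene; 7 (4-bromobut-3-yn-1-yl)benzene
Product: 8 1-methoxy-2-(8-phenylocta-3,5-diyn-1-yl)benzene
Conditions: CuCl (5 mol %), NH2OH·HCl, 30% aq n-BuNH2, Et2O, 0 °C, slow addition of 7
Reagents that add atoms: none
Why: Cadiot–Chodkiewicz coupling of the alkynylcopper species from 5 and CuCl with bromoalkyne 7 forms the sp–sp bond that becomes C2–C2'; NH2OH·HCl keeps copper monovalent and suppresses oxidative homocoupling, and the three conceivable diynes differ in their number of methoxy groups, which should make chromatographic separation simple.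

**Step 5**
Reactants: 9 (E)-1-bromoprop-1-ene; 10 chromium hexacarbonyl
Product: 13 pentacarbonyl[(2E)-1-methoxybut-2-en-1-ylidene]chromium, via (E)-prop-1-enyllithium 11 (not isolated), via lithium pentacarbonyl(1-oxidobut-2-enylidene)chromate 12 (not isolated)
Conditions: 9, t-BuLi (2 equiv), Et2O, −78 °C; Cr(CO)6, Et2O, 0 °C to rt; then Me3OBF4, CH2Cl2, 0 °C to rt
Reagents that add atoms: trimethyloxonium tetrafluoroborate, C[O+](C)C.F[B-](F)(F)F
Why: Fischer carbene synthesis, that is bromine–lithium exchange with retention of the E geometry, addition of the alkenyllithium to a CO ligand of Cr(CO)6 and O-methylation of the acylate by the hard electrophile Me3OBF4.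

**Step 6**
Reactants: 8 1-methoxy-2-(8-phenylocta-3,5-diyn-1-yl)benzene; 13 pentacarbonyl[(2E)-1-methoxybut-2-en-1-ylidene]chromium (two equivalents consumed)
Product: 16 5,5'-dimethoxy-6-[2-(2-methoxyphenyl)ethyl]-3,3'-dimethyl-6'-(2-phenylethyl)biphenyl-2,2'-diol, via ring A monoadduct 14 (not isolated), via ring B monoadduct 15 (not isolated)
Conditions: 13 (2.6 equiv, two portions), THF, 55 °C, argon, 24–48 h; then air, Et2O, rt
Reagents that add atoms: none
Why: Thermal loss of one CO ligand from 13 frees a site on zerovalent chromium, one triple bond of 8 inserts into the Cr=C bond (C1–C6) to give a vinylcarbene complex, a CO ligand migrates onto the new carbene carbon (C2–C3) to give a chromium-bound dienylketene, and ring closure followed by keto–enol tautomerisation gives the 4-methoxyphenol 14 or 15, whose remaining aryl alkyl alkyne runs through the same sequence with a second molecule of 13. The reaction type is the Dötz benzannulation of an alkenyl(alkoxy)carbene complex, and its twofold use on conjugated 1,3-diynes to build 2,2'-biphenols is established. Ring A and ring B each close by 6π electrocyclisation of the dienylketene, which forms C3–C4, so the crowded C2–C2' bond is never made by a coupling but is carried in as the central single bond of the diyne. No stereocentre is formed, and the tetra-ortho-substituted axis arises in racemic form. The step needs the same sense of insertion at both triple bonds, outer (chain) carbon to the carbene carbon and inner carbon to CO: in the first insertion the conjugating alkynyl substituent stabilises the carbene carbon that forms next to chromium and so behaves as the large group, and in the second the 2,6-disubstituted aryl group is by far the larger substituent. Which triple bond reacts first does not matter because 14 and 15 converge on 16, alkenyl complexes give phenols rather than indenes or cyclobutenones, the excess of 13 drives the slower second annulation, and air at the end frees the product from chromium.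

**Step 7**
Reactants: 16 5,5'-dimethoxy-6-[2-(2-methoxyphenyl)ethyl]-3,3'-dimethyl-6'-(2-phenylethyl)biphenyl-2,2'-diol
Product: 17 2-[2-(2-methoxyphenyl)ethyl]-5,5'-dimethyl-2'-(2-phenylethyl)[1,1'-bi(cyclohexa-1,4-diene)]-3,3',6,6'-tetrone
Conditions: (NH4)2Ce(NO3)6 (4.4 equiv), MeCN–H2O, 0 °C
Reagents that add atoms: water, O
Why: Oxidative demethylation of 4-methoxyphenols by tetravalent cerium, the usual oxidative finish of a Dötz reaction; the two-electron oxidation of the electron-rich pentasubstituted rings is much faster than any attack on the plain anisole ring, water adds at C6 and methanol leaves.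

**Step 8**
Reactants: 17 2-[2-(2-methoxyphenyl)ethyl]-5,5'-dimethyl-2'-(2-phenylethyl)[1,1'-bi(cyclohexa-1,4-diene)]-3,3',6,6'-tetrone
Product: 18 4-[2-(2-methoxyphenyl)ethyl]-1,1'-dimethyl-4'-(2-phenylethyl)[3,3'-bi(7-oxabicyclo[4.1.0]hept-3-ene)]-2,2',5,5'-tetrone (C4–C5 epoxide in each ring, cis-fused, mixture of diastereomers)
Conditions: 30% aq H2O2, Na2CO3, THF–H2O, 0 °C
Reagents that add atoms: hydrogen peroxide, OO
Why: Weitz–Scheffer nucleophilic epoxidation of a quinone, in which hydroperoxide adds to C5, the only unsubstituted enedione carbon of each ring, while the tetrasubstituted C1=C2 bond beside the axis is shielded; the ring fusion forces each epoxide to be cis, and the relative configuration between the rings is left uncontrolled because step 9 erases all four centres.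

**Step 9**
Reactants: 18 the bis-epoxide of step 8
Product: 19 4,4'-dihydroxy-2-[2-(2-methoxyphenyl)ethyl]-5,5'-dimethyl-2'-(2-phenylethyl)[1,1'-bi(cyclohexa-1,4-diene)]-3,3',6,6'-tetrone (CNP0202346.0)
Conditions: H2SO4 on SiO2, THF, rt
Reagents that add atoms: none
Why: Acid-promoted isomerisation of a 2,3-epoxy-1,4-dione bearing an epoxide hydrogen to the 2-hydroxyquinone (the reaction that turns 2-methylnaphthoquinone oxide into its 3-hydroxyquinone); C4–O cleavage and loss of the C5 proton leave the oxygen on C5, restore C4=C5 and give the stabilised vinylogous acid, and the supported acid is mild enough to spare the anisole ring.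

**Compound list**

| No. | Name | SMILES | Role |
|---|---|---|---|
| 1 | 1-(trimethylsilyl)prop-1-yne | CC#C[Si](C)(C)C | starting material |
| 2 | 2-methoxybenzyl chloride | COc1ccccc1CCl | starting material |
| 3 | 3-(trimethylsilyl)prop-2-ynyllithium | [Li]CC#C[Si](C)(C)C | intermediate |
| 4 | [4-(2-methoxyphenyl)but-1-yn-1-yl]trimethylsilane | COc1ccccc1CCC#C[Si](C)(C)C | intermediate |
| 5 | 1-(but-3-yn-1-yl)-2-methoxybenzene | COc1ccccc1CCC#C | intermediate |
| 6 | 4-phenylbut-1-yne | C#CCCc1ccccc1 | starting material |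
| 7 | (4-bromobut-3-yn-1-yl)benzene | BrC#CCCc1ccccc1 | intermediate |
| 8 | 1-methoxy-2-(8-phenylocta-3,5-diyn-1-yl)benzene | COc1ccccc1CCC#CC#CCCc1ccccc1 | intermediate |
| 9 | (E)-1-bromoprop-1-ene | C/C=C/Br | starting material |
| 10 | chromium hexacarbonyl | O=C=[Cr](=C=O)(=C=O)(=C=O)(=C=O)=C=O | starting material |
| 11 | (E)-prop-1-enyllithium | C/C=C/[Li] | intermediate |
| 12 | lithium pentacarbonyl[(2E)-1-oxidobut-2-en-1-ylidene]chromate | [Li+].[O-]C(/C=C/C)=[Cr](=C=O)(=C=O)(=C=O)(=C=O)=C=O | intermediate |
| 13 | pentacarbonyl[(2E)-1-methoxybut-2-en-1-ylidene]chromium | COC(/C=C/C)=[Cr](=C=O)(=C=O)(=C=O)(=C=O)=C=O | intermediate |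
| 14 | ring A monoadduct: 4-methoxy-3-[2-(2-methoxyphenyl)ethyl]-6-methyl-2-(4-phenylbut-1-yn-1-yl)phenol | COc1ccccc1CCc1c(OC)cc(C)c(O)c1C#CCCc1ccccc1 | intermediate |
| 15 | ring B monoadduct: 4-methoxy-2-[4-(2-methoxyphenyl)but-1-yn-1-yl]-6-methyl-3-(2-phenylethyl)phenol | COc1ccccc1CCC#Cc1c(O)c(C)cc(OC)c1CCc1ccccc1 | intermediate |
| 16 | 5,5'-dimethoxy-6-[2-(2-methoxyphenyl)ethyl]-3,3'-dimethyl-6'-(2-phenylethyl)biphenyl-2,2'-diol | COc1ccccc1CCc1c(OC)cc(C)c(O)c1-c1c(O)c(C)cc(OC)c1CCc1ccccc1 | intermediate |
| 17 | 2-[2-(2-methoxyphenyl)ethyl]-5,5'-dimethyl-2'-(2-phenylethyl)[1,1'-bi(cyclohexa-1,4-diene)]-3,3',6,6'-tetrone | COc1ccccc1CCC1=C(C2=C(CCc3ccccc3)C(=O)C=C(C)C2=O)C(=O)C(C)=CC1=O | intermediate |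
| 18 | 4-[2-(2-methoxyphenyl)ethyl]-1,1'-dimethyl-4'-(2-phenylethyl)[3,3'-bi(7-oxabicyclo[4.1.0]hept-3-ene)]-2,2',5,5'-tetrone, cis-fused epoxides, mixture of diastereomers | COc1ccccc1CCC1=C(C2=C(CCc3ccccc3)C(=O)C3OC3(C)C2=O)C(=O)C2(C)OC2C1=O | intermediate |
| 19 | 4,4'-dihydroxy-2-[2-(2-methoxyphenyl)ethyl]-5,5'-dimethyl-2'-(2-phenylethyl)[1,1'-bi(cyclohexa-1,4-diene)]-3,3',6,6'-tetrone | COc1ccccc1CCC1=C(C2=C(CCc3ccccc3)C(=O)C(O)=C(C)C2=O)C(=O)C(C)=C(O)C1=O | target |

Total step count: 9.
Longest linear sequence: 7 (steps 1, 2, 4, 6, 7, 8, 9).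

**Steps most likely to fail**

**Step 6.**
- What may go wrong:
  - The second annulation may stall at the hindered aryl alkyne.
  - Part of the first insertion may take the opposite sense.
  - The free ortho-alkynylphenol may add to its own triple bond.
- The fallback is a sequential annulation with a capped phenol. It sets out from 8 and returns at 17.
- One equivalent of 13 (THF, 55 °C) is used and 14 and 15 are isolated, which also allows any product of wrong-sense insertion to be removed.
- MeI and K2CO3 in acetone then give the methyl ether of 14 F1 and the methyl ether of 15 F2.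
- This mixture no longer has an acidic OH beside the triple bond. It is heated with fresh 13 to give the ring A O-methylated biaryl F3 and the ring B O-methylated biaryl F4.
- (NH4)2Ce(NO3)6 in aqueous MeCN oxidises 1,4-dimethoxyarene and 4-methoxyphenol rings alike, so both compounds converge on 17.

**Step 8.**
- What may go wrong:
  - The epoxide may open prematurely in the alkaline peroxide, and the resulting hydroxyquinone may then be degraded oxidatively.
  - Base may tautomerise the alkylquinone towards a quinone methide.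
- The fallback is oxidative amination and hydrolysis. It sets out from 17 and returns at 19, bypassing steps 8 and 9.
- Me2NH in EtOH–THF under air adds to C5 of both rings (conjugate addition, then reoxidation by air) to give the bis(dimethylamino)quinone F5.
- F5 is a vinylogous amide, which dilute aqueous HCl in dioxane at reflux should hydrolyse to 19.

**Step 9.**
- What may go wrong:
  - The tethered anisole ring may attack the acid-activated enedione.
  - Hydration may occur without the following dehydration.
  - Only one of the two epoxides may isomerise.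
- The fallback carries the C5 oxygen through the benzannulation, so no late oxygenation is needed. It sets out from 8 and 10 and returns at 19.
- The Z isomer of commercial ethyl prop-1-enyl ether is lithiated at the α carbon (t-BuLi, THF, −78 to 0 °C) to (Z)-1-ethoxyprop-1-enyllithium F6.
- With 10 this gives lithium pentacarbonyl[(2Z)-2-ethoxy-1-oxidobut-2-en-1-ylidene]chromate F7, and with Me3OBF4 it gives pentacarbonyl[(2Z)-2-ethoxy-1-methoxybut-2-en-1-ylidene]chromium F8. F8 is the open-chain relative of the well-behaved dihydropyranyl carbene complexes.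
- Twofold benzannulation of 8 under the conditions of step 6 passes through the ethoxy ring A monoadduct F9 and the ethoxy ring B monoadduct F10 and gives the 4,4'-diethoxybiphenol F11.
- (NH4)2Ce(NO3)6 gives the bis(ethoxyquinone) F12. Its vinylogous ester groups are hydrolysed by aqueous NaOH in MeOH–THF at rt, followed by acidification, to 19.

**Further compounds**
F1 | step 6 | methyl ether of 14: 1,4-dimethoxy-2-[2-(2-methoxyphenyl)ethyl]-5-methyl-3-(4-phenylbut-1-yn-1-yl)benzene | COc1ccccc1CCc1c(OC)cc(C)c(OC)c1C#CCCc1ccccc1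
F2 | step 6 | methyl ether of 15: 1,4-dimethoxy-3-[4-(2-methoxyphenyl)but-1-yn-1-yl]-5-methyl-2-(2-phenylethyl)benzene | COc1ccccc1CCC#Cc1c(OC)c(C)cc(OC)c1CCc1ccccc1
F3 | step 6 | ring A O-methylated biaryl: 2',5,5'-trimethoxy-6'-[2-(2-methoxyphenyl)ethyl]-3,3'-dimethyl-6-(2-phenylethyl)biphenyl-2-ol | COc1ccccc1CCc1c(OC)cc(C)c(OC)c1-c1c(O)c(C)cc(OC)c1CCc1ccccc1
F4 | step 6 | ring B O-methylated biaryl: 2',5,5'-trimethoxy-6-[2-(2-methoxyphenyl)ethyl]-3,3'-dimethyl-6'-(2-phenylethyl)biphenyl-2-ol | COc1ccccc1CCc1c(OC)cc(C)c(O)c1-c1c(OC)c(C)cc(OC)c1CCc1ccccc1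
F5 | step 8 | bis(dimethylamino)quinone: 4,4'-bis(dimethylamino)-2-[2-(2-methoxyphenyl)ethyl]-5,5'-dimethyl-2'-(2-phenylethyl)[1,1'-bi(cyclohexa-1,4-diene)]-3,3',6,6'-tetrone | COc1ccccc1CCC1=C(C2=C(CCc3ccccc3)C(=O)C(N(C)C)=C(C)C2=O)C(=O)C(C)=C(N(C)C)C1=O
F6 | step 9 | (Z)-1-ethoxyprop-1-enyllithium | C/C=C(\OCC)[Li]
F7 | step 9 | lithium pentacarbonyl[(2Z)-2-ethoxy-1-oxidobut-2-en-1-ylidene]chromate | C/C=C(\OCC)C([O-])=[Cr](=C=O)(=C=O)(=C=O)(=C=O)=C=O.[Li+]
F8 | step 9 | pentacarbonyl[(2Z)-2-ethoxy-1-methoxybut-2-en-1-ylidene]chromium | C/C=C(\OCC)C(OC)=[Cr](=C=O)(=C=O)(=C=O)(=C=O)=C=O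
F9 | step 9 | ethoxy ring A monoadduct: 3-ethoxy-4-methoxy-5-[2-(2-methoxyphenyl)ethyl]-2-methyl-6-(4-phenylbut-1-yn-1-yl)phenol | COc1ccccc1CCc1c(OC)c(OCC)c(C)c(O)c1C#CCCc1ccccc1
F10 | step 9 | ethoxy ring B monoadduct: 3-ethoxy-4-methoxy-6-[4-(2-methoxyphenyl)but-1-yn-1-yl]-2-methyl-5-(2-phenylethyl)phenol | COc1ccccc1CCC#Cc1c(O)c(C)c(OCC)c(OC)c1CCc1ccccc1
F11 | step 9 | 4,4'-diethoxybiphenol: 4,4'-diethoxy-5,5'-dimethoxy-6-[2-(2-methoxyphenyl)ethyl]-3,3'-dimethyl-6'-(2-phenylethyl)biphenyl-2,2'-diol | COc1ccccc1CCc1c(OC)c(OCC)c(C)c(O)c1-c1c(O)c(C)c(OCC)c(OC)c1CCc1ccccc1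
F12 | step 9 | bis(ethoxyquinone): 4,4'-diethoxy-2-[2-(2-methoxyphenyl)ethyl]-5,5'-dimethyl-2'-(2-phenylethyl)[1,1'-bi(cyclohexa-1,4-diene)]-3,3',6,6'-tetrone | COc1ccccc1CCC1=C(C2=C(CCc3ccccc3)C(=O)C(OCC)=C(C)C2=O)C(=O)C(C)=C(OCC)C1=O
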